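- As the chemist asked to rank these flasks, I began with cold amber and sought a bracket for its Q before judging the forecast.

| flask | X | J | temperature | remark | time |
|---|---|---|---|---|---|
| midnight | 1.5 M | 0.71 M | −45 °C | run made earlier |  |
| spring | 1.5 M | 2.1 M | −10 °C | run made earlier |  |
| summer | 1.4 M | 1.65 M | −45 °C | run made earlier |  |
| amber | 1.5 M | 1.65 M | −40 °C |  | 3.0 d |
| grey | 0.50 M | 1.20 M | 20 °C |  | 3.0 d |
| teal | 1.5 M | 1.65 M | 0 °C |  | 3.0 d |
| blue | 1.0 M | 0.800 M | −15 °C |  | 3.0 d |
| green | 2.5 M | 0.500 M | −20 °C |  | 3.0 d |

- midnight (time / d: Q / %): 2.50: 3.3; 4.00: 6.2; 6.00: 9.5; 10.0: 13.2; 15.0: 18.5; 30.0: 27.0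
- spring (time / d: Q / %): 0.333: 10.7; 1.04: 36.0; 1.67: 50.6; 2.50: 58.6; 4.00: 61.9; 5.00: 62.4
- summer (time / d: Q / %): 6.00: 10.4; 12.0: 21.0; 15.0: 25.0; 25.0: 39.3; 30.0: 43.4

(readings scatter by 0.5 percentage points)

- as a solid, counted per litre of solution: J
- on the list of suspects stand: X + L -> Q; X + L -> G; L + Q -> E; L + G -> E; J <-> L
- at the start none of J is in solution

- the flasks put in order of amount of Q, in percent of the X charged, best first, at 3.0 d (amber / grey / teal / blue / green)
- the amount of Q, in percent of the X charged of the flask you put first, at 3.0 d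
- the amount of Q, in percent of the X charged of the flask you put last, at 3.0 d

- Midnight read 9.5% and summer 10.4% at 6.00 d, although midnight held less J, so I took dissolved L as capped while solid J lasted, and Q formation as pseudo-first-order in X.
- I defined a Q constant: minus the logarithm of the part of X not yet Q, divided by the time. Summer's last reading gave 0.0190 /d, and spring's reading at 1.04 d gave 0.429 /d, which lie 1.35 powers of ten apart.
- These two alone placed amber's Q between 5.53% and 72.4%, which was too wide.
- Amber stands 0.143 of the way from summer to spring in degrees. A straight line in logarithm against degrees runs under a single Arrhenius curve, so the Q constant of amber, κ, is at least 0.0296 /d. That raised the lower bound to 8.50%.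
- For the upper bound I let Q take a share of consumed X no smaller than spring's plateau reading, 62.4%, the lowest share I could defend. The straight line runs low, so it could not serve here: the fraction of the way in reciprocal absolute temperature is the fraction in degrees times the ratio of spring's absolute temperature to amber's, and that ratio is under 1.50. Stretching the fraction by this factor gave a constant for all X of at most 0.0760 /d and a ceiling of 12.7%.
- The forecast ran teal > grey > blue > green > amber, with 57% on top (52% to 61%) and 10% at the bottom (8.5% to 12%), saying “Amber: slow, about 10%.” Its amber value lay inside my bracket.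
- The flasks ran teal > blue > grey > green > amber, and amber gave 9.83%, inside the bracket, with teal at 52.4%.

    X + L → Q (k = 3.80 × 10⁻⁵ /M/s, Ea = 56.0 kJ/mol)
    X + L → G (k = 2.30 × 10⁻⁵ /M/s, Ea = 72.0 kJ/mol)
    L + Q → E (k = 1.80 × 10⁻⁶ /M/s, Ea = 61.0 kJ/mol)
    L + G → E (k = 4.40 × 10⁻⁵ /M/s, Ea = 77.0 kJ/mol)
    J ⇌ L, rate k5*(cs5 - [L]) while solid is left; crystals form when [L] > cs5 (solubility = 0.840 M, k = 3.50 × 10⁻⁵ /s)
    (constants at 0 °C)

- At 3.00 d amber held L at 0.819 M, made 1.02 times as fast as it was used, with J at 39.7% of its own charge. Amber's Q constant read from its result is 0.0345 /d, above κ, as a lower bound requires.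
- For amber read at 40 h, κ gives at least 4.82%, and the ceiling reckoning gives 7.42%. The computed flask holds 5.09% of Q, between them.

The numbers in the tables are simulated with constants of no real substance.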